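# Synthesis plan for (4S,6R)-4,6-dihydroxy-6-[(2S,10Z)-2-hydroxyheptadec-10-enyl]cyclohex-2-en-1-one (22)

## The problem

Compound 22 is a single cyclohex-2-en-1-one ring (C1 carbonyl, C2=C3, C4 secondary carbinol, C5 methylene, C6 tertiary carbinol). Its only appendage is a 17-carbon chain C1′–C17′ on the fully substituted C6, with a secondary carbinol at C2′ and an isolated (Z)-alkene at C10′=C11′. There is no ring fusion to build. The task is to join ring and chain through an oxygenated quaternary carbon and to carry the (Z)-alkene through unchanged.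

The three stereocentres, C4 (S), C6 (R) and C2′ (S), are each separated from the next by a methylene group, so 1,2-induction is not available. C2′ and C4 lie 1,5 to each other, syn across C6, and cannot control one another; both are best bought. C6 lies 1,3 to C4 inside the ring, so C4 can steer it once a six-membered transition state exists, and a chiral catalyst can reinforce that.

Several groups limit the chemistry. The (Z)-alkene rules out hydrogenation, ozone and long exposure to palladium hydrides. The C1/C6 α-ketol can undergo an acyloin shift under base. The γ-hydroxy enone, and every β-oxygenated ketone on the way, loses water or silanol easily, ultimately toward aromatic products.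

The enabling feature is that C6, in the ring-opened form, is a carbonyl-level carbon with two CH2–CH(O) arms, C5–C4 and C1′–C2′. This 1,3,5-oxygen pattern is what one acyl-anion carbon and two terminal epoxides deliver. Only the C1–C6 bond then remains, between an aldehyde carbon and a ketone carbon, which is the pair an acyloin-type closure turns directly into the α-ketol.

## Retrosynthesis

**22 back to 19.** No skeletal bond is cut first. The three silyl groups of 21 are put back and the C2=C3 double bond is removed through silyl enol ether 20 to the saturated α-ketol 19. Carrying the alkene from the start would expose a hindered dithiane anion to SN2′ and conjugate pathways. Ketol 19 can enolise only toward C2, because C6 has no hydrogen, so the position of the new double bond needs no control. 19 lacks the acid-sensitive γ-hydroxy enone. The forward steps must dehydrogenate without moving the (Z)-alkene and must remove silicon without dehydrating the ring.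

**19 back to 18 (C1–C6).** This is the one ring bond left after the key union. A carbene-catalysed crossed benzoin is redox-neutral, gives the α-ketol directly, and offers two control elements for C6: the chair of the forming ring with the C4 silyloxy group equatorial, and the chirality of the catalyst. Precursor 18 is acyclic and holds only the two purchased stereocentres. The closure must outrun aldol and β-elimination pathways and must place C6–O cis to C4–O.

**18 back to 15.** These are changes of functional groups only: the C6 ketone is returned to its dithiane (17), the C1 aldehyde to its dimethyl acetal (16), and the C4 silyl ether to the free alcohol (15). The order matters. C4–OH must be capped before the aldehyde is freed, otherwise a five-membered lactol would form. The acetal is hydrolysed while C6 is still a dithiane, so that the β-silyloxy ketone never meets acid.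

**15 back to 11, 6 and 10 (C6–C1′ and C5–C6).** Both bonds to the latent C6 are cut at once. Aldol constructions of the same bonds would have to induce the 1,5-syn relation of C2′ and C4. Two separate dithiane alkylations would cost three extra operations. The three precursors are a silyl dithiane 11 and two monosubstituted epoxides, 6 and 10. The forward reaction must attack terminal epoxide carbons and must use the two epoxides in strict order.

**6 back to 1 and 3 (C3′–C4′).** Epoxide 6 is traced through chlorohydrin 5 to (S)-epichlorohydrin 3, which supplies C1′–C3′ and the C2′ configuration, and to bromide 2, made from the commercial (Z)-alkenol 1. Buying the (Z)-alkene avoids any alkyne reduction or Wittig step. Copper catalysis has to direct the Grignard reagent 4 to the epoxide carbon and not to the chloride.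

**10 back to 7.** Epoxide 10 is the slow-reacting enantiomer of racemic 9 in a hydrolytic kinetic resolution. 9 comes from alkene 8 by peracid epoxidation and 8 from pent-4-enal 7 by acetalisation. The resolution discards half the material, but on a five-carbon piece made in two steps, and it fixes C4 with the reliability of a catalyst-controlled process.

## Roads not taken

**Alternative 1:** The cut is at C1′–C2′ and at the C6–O bond: the ring is made first and the chain arrives as a nitrile oxide. In the forward step the magnesium alkoxide of cis-dienol A1 binds nitrile oxide A2 and delivers its oxygen to C6 on the face of the C1 oxygen, giving spiro-isoxazoline A3.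
- Merits: C6 is set by hydroxyl-directed delivery on a rigid ring, a firmer control element than the chosen plan has for this centre. The long chain joins late.
- Weak points: C2′ arrives as C=N. After N–O cleavage it is a ketone β to a tertiary carbinol, open to retro-aldol cleavage of C6–C1′, and it must be reduced to the anti diol by internal hydride delivery (Evans–Saksena reduction), so a third stereocentre is still induced and not bought. The N–O cleavage has to spare the (Z)-alkene. A1 is an aromatisation-prone dienol with two stereocentres that needs its own asymmetric synthesis, and C1 must be reoxidised.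
- Comparison: the chosen plan concedes the better C6 control. Against it, C2′ and C4 come from 6 and 10 with full certainty, and the whole carbon skeleton 15 is reached in one flask.

**Alternative 2:** The cut is at C3–C4, with C6 traced to the tertiary carbinol of quinic acid A4. In the forward step CrCl2 (divalent chromium) with catalytic NiCl2 (divalent nickel) turns the (Z)-β-iodoenone of A5 into a vinylchromium species that adds to the C4 aldehyde (Nozaki–Hiyama–Kishi closure) to give A6.
- Merits: the configuration of C6 is beyond question, and the enone is formed in the ring closure, so no dehydrogenation is needed. In both respects this road is better than the chosen one.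
- Weak points: C4 is created in the closure, 1,3 to C6 across the forming ring with only an acetal on C6 to bias it. The ring of A4 has to be opened and most of its oxygenated carbons reworked, which is long. The (Z)-β-iodoenone next to an aldehyde in A5 is a labile Michael acceptor. C2′ and the chain must be attached by a separate asymmetric step, and chromium is used in excess.
- Comparison: the chosen plan reverses the distribution of risk, with C4 secure and C6 controlled in the closure, and it is much shorter.

**Alternative 3:** The cut is at C2–C3 together with the C4–O bond. In the forward step piperidine condenses the β-keto sulfoxide carbon C2 of A7 with its C3 aldehyde (Knoevenagel), the 2-sulfinyl enone moves its double bond to C3–C4, and Mislow–Evans [2,3] shift with sulfenate cleavage gives A8.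
- Merits: enone and C4–OH appear in one operation, with no protecting group at C4 and no dehydrogenation. This endgame is more step-economic than the chosen one.
- Weak points: C4 is set by a [2,3] shift whose face depends on an epimerisable sulfoxide-bearing C2, with only the remote C6 to bias it. Under amine base the 4-hydroxy enone is one dehydration away from a dienone and from aromatic products, and the free α-ketol is exposed to the same base. The plan gives no help with C6 or C2′, which A7 must already contain.
- Comparison: the chosen plan needs three more steps after ring closure, but it fixes C4 and C2′ from the epoxides and leaves only C6 to be controlled.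

Key step: step 7

Assumption: the (5aR,10bS) antipode of the triazolium salt in step 11 is taken as the one whose facial preference matches the chair preference of the substrate; its mirror image is equally available and would be used in the same step if the sense proves opposite.

## Route

Step 1
Reactants: 1 (Z)-tetradec-7-en-1-ol
Product: 2 (Z)-1-bromotetradec-7-ene
Conditions: CBr4, PPh3, CH2Cl2, 0 °C to rt
Reagents that add atoms: carbon tetrabromide, BrC(Br)(Br)Br
Why: Appel reaction; the primary alcohol is displaced at CH2 under neutral conditions that leave the (Z)-alkene untouched.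

Step 2
Reactants: 2 (Z)-1-bromotetradec-7-ene; 3 (S)-epichlorohydrin
Product: 5 (2S,10Z)-1-chloroheptadec-10-en-2-ol, via (Z)-tetradec-7-enylmagnesium bromide 4 (not isolated)
Conditions: Mg, THF, 40 °C; then CuI (10 mol%), 3, THF, −40 to 0 °C; aq. NH4Cl
Reagents that add atoms: none
Why: Copper-catalysed Grignard opening of an epoxide; the organocopper species attacks the unsubstituted epoxide carbon faster than it displaces chloride. No bond at the stereocentre breaks, so the future C2′ keeps the configuration of 3.

Step 3
Reactants: 5 (2S,10Z)-1-chloroheptadec-10-en-2-ol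
Product: 6 (S)-2-[(Z)-pentadec-8-enyl]oxirane
Conditions: NaOH (powdered), Et2O, rt
Reagents that add atoms: none
Why: Intramolecular Williamson closure of the chlorohydrin; the alkoxide displaces chloride at the primary carbon, so the carbinol centre is retained and the epoxide is (S).

Step 4
Reactants: 7 pent-4-enal
Product: 8 5,5-dimethoxypent-1-ene
Conditions: HC(OMe)3, p-TsOH·H2O (cat.), MeOH, rt
Reagents that add atoms: trimethyl orthoformate, COC(OC)OC
Why: Acid-catalysed acetalisation driven by the orthoformate as water scavenger; the terminal alkene is inert.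

Step 5
Reactants: 8 5,5-dimethoxypent-1-ene
Product: 9 rac-2-(3,3-dimethoxypropyl)oxirane
Conditions: mCPBA, CH2Cl2, 0 °C to rt
Reagents that add atoms: 3-chloroperoxybenzoic acid, OOC(=O)c1cccc(Cl)c1
Why: Prilezhaev epoxidation of a monosubstituted alkene; the anhydrous medium spares the dimethyl acetal, and the epoxide is racemic at this stage.

Step 6
Reactants: 9 rac-2-(3,3-dimethoxypropyl)oxirane
Product: 10 (R)-2-(3,3-dimethoxypropyl)oxirane
Conditions: (R,R)-N,N′-bis(3,5-di-tert-butylsalicylidene)-1,2-cyclohexanediaminocobalt acetate (trivalent cobalt, 0.5 mol%), H2O (0.55 equiv), THF (minimal), 0 °C to rt; distillation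
Reagents that add atoms: none
Why: Hydrolytic kinetic resolution of a terminal epoxide; the (R,R) complex hydrolyses the (S)-enantiomer of a monoalkyl oxirane much faster. With slightly more than half an equivalent of water the (R)-epoxide should remain and is separated from the diol by distillation; this sets the future C4.

Step 7
Reactants: 11 2-(tert-butyldimethylsilyl)-1,3-dithiane; 6 (S)-2-[(Z)-pentadec-8-enyl]oxirane; 10 (R)-2-(3,3-dimethoxypropyl)oxirane
Product: 15 (2R)-1-{2-[(2S,10Z)-2-(tert-butyldimethylsilyloxy)heptadec-10-enyl]-1,3-dithian-2-yl}-5,5-dimethoxypentan-2-ol, via 2-lithio-2-silyl-dithiane 12 (not isolated), via lithium alkoxide 13 (not isolated), via relayed dithiane anion 14 (not isolated)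
Conditions: t-BuLi (1.05 equiv), Et2O, −78 to −45 °C; 6 (1.0 equiv), Et2O, −78 to −25 °C; then 10 (1.2 equiv), HMPA, THF, −78 °C to rt; aq. NH4Cl
Reagents that add atoms: none
Why: tert-Butyllithium removes the C2 proton of 11 to give 12, which in ether opens 6 by SN2 attack at the unsubstituted epoxide carbon (C1′) to give alkoxide 13. In ether the alkoxide is tightly aggregated and silicon stays on carbon; HMPA loosens the ion pair and triggers 1,4-Brook migration of the silyl group to the C2′ oxygen, which regenerates a dithiane carbanion 14 at the future C6. Anion 14 opens 10 at its unsubstituted carbon (C5), so C6–C1′ and C5–C6 form in one flask. The closest known reaction type is the solvent-controlled linchpin coupling of 2-silyl-1,3-dithianes with two different terminal epoxides, an anion relay through Brook rearrangement. No ring closes and no stereocentre is created: C2′ and C4 come unchanged from 6 and 10 because only CH2–O bonds break. The step needs terminal regioselectivity, which the hindered carbanions and the monosubstituted epoxides secure. It also needs strict ordering of the two electrophiles, which follows from adding one equivalent of 6 without HMPA and introducing HMPA only with 10. The dimethyl acetal and the remote (Z)-alkene are inert to the lithium species at these temperatures, and the product carries C2′–O as silyl ether and C4–O as free alcohol.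

Step 8
Reactants: 15 (2R)-1-{2-[(2S,10Z)-2-(tert-butyldimethylsilyloxy)heptadec-10-enyl]-1,3-dithian-2-yl}-5,5-dimethoxypentan-2-ol
Product: 16 2-[(2R)-2-(tert-butyldimethylsilyloxy)-5,5-dimethoxypentyl]-2-[(2S,10Z)-2-(tert-butyldimethylsilyloxy)heptadec-10-enyl]-1,3-dithiane
Conditions: TBSCl, imidazole, DMAP (cat.), DMF, rt to 40 °C
Reagents that add atoms: tert-butyldimethylsilyl chloride, CC(C)(C)[Si](C)(C)Cl
Why: Standard silylation of a secondary alcohol; the basic conditions spare the dimethyl acetal, which a silyl triflate could ionise, and the capped C4 oxygen can no longer form a lactol with the C1 aldehyde.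

Step 9
Reactants: 16 2-[(2R)-2-(tert-butyldimethylsilyloxy)-5,5-dimethoxypentyl]-2-[(2S,10Z)-2-(tert-butyldimethylsilyloxy)heptadec-10-enyl]-1,3-dithiane
Product: 17 (4R)-4-(tert-butyldimethylsilyloxy)-5-{2-[(2S,10Z)-2-(tert-butyldimethylsilyloxy)heptadec-10-enyl]-1,3-dithian-2-yl}pentanal
Conditions: PPTS (cat.), acetone/H2O (10:1), 50 °C
Reagents that add atoms: water, O
Why: Mild acid hydrolysis of a dimethyl acetal; the dithiane and the secondary silyl ethers tolerate pyridinium tosylate, and C6 is still masked, so no β-silyloxy ketone is exposed to acid.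

Step 10
Reactants: 17 (4R)-4-(tert-butyldimethylsilyloxy)-5-{2-[(2S,10Z)-2-(tert-butyldimethylsilyloxy)heptadec-10-enyl]-1,3-dithian-2-yl}pentanal
Product: 18 (4R,8S,16Z)-4,8-bis(tert-butyldimethylsilyloxy)-6-oxotricos-16-enal
Conditions: MeI (excess), CaCO3, MeCN/H2O (9:1), 45 °C
Reagents that add atoms: water, O
Why: Alkylative hydrolysis of a 1,3-dithiane; S-methylation makes sulfur a leaving group and water delivers the ketone at near-neutral pH, which spares the aldehyde, the alkene and the β-silyloxy groups. The keto aldehyde is used directly.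

Step 11
Reactants: 18 (4R,8S,16Z)-4,8-bis(tert-butyldimethylsilyloxy)-6-oxotricos-16-enal
Product: 19 (2R,4R)-4-(tert-butyldimethylsilyloxy)-2-[(2S,10Z)-2-(tert-butyldimethylsilyloxy)heptadec-10-enyl]-2-hydroxycyclohexan-1-one
Conditions: (5aR,10bS)-5a,10b-dihydro-2-(pentafluorophenyl)-4H,6H-indeno[2,1-b][1,2,4]triazolo[4,3-d][1,4]oxazinium tetrafluoroborate (15 mol%), Et3N (15 mol%), toluene (0.05 M), rt
Reagents that add atoms: none
Why: Intramolecular crossed benzoin (carbene-catalysed aldehyde–ketone acyloin closure) of an aliphatic 1,6-keto aldehyde; the carbene-bound acyl-anion equivalent at C1 adds to the C6 ketone through a six-membered chair and gives the α-ketol in the final oxidation state. C6 is set here: with the C4 silyloxy group and the azolium unit equatorial, the ketone oxygen must sit equatorial to accept the hydroxyl proton, which is cis to C4–O, and the chiral aminoindanol backbone is chosen to favour the same face. C4 and C2′ are not touched (the ring carbons C6 and C4 of the target are C2 and C4 in the name of 19).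

Step 12
Reactants: 19 (2R,4R)-4-(tert-butyldimethylsilyloxy)-2-[(2S,10Z)-2-(tert-butyldimethylsilyloxy)heptadec-10-enyl]-2-hydroxycyclohexan-1-one
Product: 20 (4R,6R)-4-(tert-butyldimethylsilyloxy)-6-[(2S,10Z)-2-(tert-butyldimethylsilyloxy)heptadec-10-enyl]-1,6-bis(trimethylsilyloxy)cyclohex-1-ene
Conditions: TMSOTf (2.5 equiv), Et3N, CH2Cl2, −78 to 0 °C
Reagents that add atoms: trimethylsilyl trifluoromethanesulfonate, C[Si](C)(C)OS(=O)(=O)C(F)(F)F
Why: Soft enolisation to the silyl enol ether with silylation of the tertiary hydroxyl in the same operation; only C2 carries α-hydrogens, so a single enol ether regioisomer can form.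

Step 13
Reactants: 20 (4R,6R)-4-(tert-butyldimethylsilyloxy)-6-[(2S,10Z)-2-(tert-butyldimethylsilyloxy)heptadec-10-enyl]-1,6-bis(trimethylsilyloxy)cyclohex-1-ene
Product: 21 (4S,6R)-4-(tert-butyldimethylsilyloxy)-6-[(2S,10Z)-2-(tert-butyldimethylsilyloxy)heptadec-10-enyl]-6-(trimethylsilyloxy)cyclohex-2-en-1-one
Conditions: Pd(OAc)2 (1.1 equiv), MeCN, rt
Reagents that add atoms: none
Why: Saegusa–Ito oxidation; the palladium enolate formed from the silyl enol ether undergoes β-hydride elimination toward C3 and gives the C2=C3 enone. Room temperature and acetonitrile keep the isolated (Z)-alkene out of the reaction.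

Step 14
Reactants: 21 (4S,6R)-4-(tert-butyldimethylsilyloxy)-6-[(2S,10Z)-2-(tert-butyldimethylsilyloxy)heptadec-10-enyl]-6-(trimethylsilyloxy)cyclohex-2-en-1-one
Product: 22 (4S,6R)-4,6-dihydroxy-6-[(2S,10Z)-2-hydroxyheptadec-10-enyl]cyclohex-2-en-1-one
Conditions: HF·pyridine, pyridine, THF, 0 °C to rt
Reagents that add atoms: none
Why: Fluoride-mediated cleavage of one trimethylsilyl and two secondary tert-butyldimethylsilyl ethers; the pyridine buffer keeps the medium too weakly acidic to dehydrate the γ-hydroxy enone, and no stereocentre is affected.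

## Compound list

1 | (Z)-tetradec-7-en-1-ol | CCCCCC/C=C\CCCCCCO | starting material
2 | (Z)-1-bromotetradec-7-ene | CCCCCC/C=C\CCCCCCBr | intermediate
3 | (S)-epichlorohydrin | ClC[C@@H]1CO1 | starting material
4 | (Z)-tetradec-7-enylmagnesium bromide | CCCCCC/C=C\CCCCCC[Mg]Br | intermediate
5 | (2S,10Z)-1-chloroheptadec-10-en-2-ol | CCCCCC/C=C\CCCCCCC[C@H](O)CCl | intermediate
6 | (S)-2-[(Z)-pentadec-8-enyl]oxirane | CCCCCC/C=C\CCCCCCC[C@H]1CO1 | intermediate
7 | pent-4-enal | C=CCCC=O | starting material
8 | 5,5-dimethoxypent-1-ene | C=CCCC(OC)OC | intermediate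
9 | rac-2-(3,3-dimethoxypropyl)oxirane | C1OC1CCC(OC)OC | intermediate
10 | (R)-2-(3,3-dimethoxypropyl)oxirane | C1[C@H](O1)CCC(OC)OC | intermediate
11 | 2-(tert-butyldimethylsilyl)-1,3-dithiane | C[Si](C)(C1SCCCS1)C(C)(C)C | starting material
12 | 2-(tert-butyldimethylsilyl)-2-lithio-1,3-dithiane | [Li]C1(SCCCS1)[Si](C)(C)C(C)(C)C | intermediate
13 | lithium (2S,10Z)-1-[2-(tert-butyldimethylsilyl)-1,3-dithian-2-yl]heptadec-10-en-2-olate | CCCCCC/C=C\CCCCCCC[C@H](O[Li])CC1(SCCCS1)[Si](C)(C)C(C)(C)C | intermediate
14 | 2-[(2S,10Z)-2-(tert-butyldimethylsilyloxy)heptadec-10-enyl]-2-lithio-1,3-dithiane | CCCCCC/C=C\CCCCCCC[C@H](O[Si](C)(C)C(C)(C)C)CC1([Li])SCCCS1 | intermediate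
15 | (2R)-1-{2-[(2S,10Z)-2-(tert-butyldimethylsilyloxy)heptadec-10-enyl]-1,3-dithian-2-yl}-5,5-dimethoxypentan-2-ol | CCCCCC/C=C\CCCCCCC[C@H](O[Si](C)(C)C(C)(C)C)CC1(SCCCS1)C[C@H](O)CCC(OC)OC | intermediate
16 | 2-[(2R)-2-(tert-butyldimethylsilyloxy)-5,5-dimethoxypentyl]-2-[(2S,10Z)-2-(tert-butyldimethylsilyloxy)heptadec-10-enyl]-1,3-dithiane | CCCCCC/C=C\CCCCCCC[C@H](O[Si](C)(C)C(C)(C)C)CC1(SCCCS1)C[C@H](O[Si](C)(C)C(C)(C)C)CCC(OC)OC | intermediate
17 | (4R)-4-(tert-butyldimethylsilyloxy)-5-{2-[(2S,10Z)-2-(tert-butyldimethylsilyloxy)heptadec-10-enyl]-1,3-dithian-2-yl}pentanal | CCCCCC/C=C\CCCCCCC[C@H](O[Si](C)(C)C(C)(C)C)CC1(SCCCS1)C[C@H](O[Si](C)(C)C(C)(C)C)CCC=O | intermediate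
18 | (4R,8S,16Z)-4,8-bis(tert-butyldimethylsilyloxy)-6-oxotricos-16-enal | CCCCCC/C=C\CCCCCCC[C@H](O[Si](C)(C)C(C)(C)C)CC(=O)C[C@H](O[Si](C)(C)C(C)(C)C)CCC=O | intermediate
19 | (2R,4R)-4-(tert-butyldimethylsilyloxy)-2-[(2S,10Z)-2-(tert-butyldimethylsilyloxy)heptadec-10-enyl]-2-hydroxycyclohexan-1-one | CCCCCC/C=C\CCCCCCC[C@H](O[Si](C)(C)C(C)(C)C)C[C@@]1(O)C[C@H](O[Si](C)(C)C(C)(C)C)CCC1=O | intermediate
20 | (4R,6R)-4-(tert-butyldimethylsilyloxy)-6-[(2S,10Z)-2-(tert-butyldimethylsilyloxy)heptadec-10-enyl]-1,6-bis(trimethylsilyloxy)cyclohex-1-ene | CCCCCC/C=C\CCCCCCC[C@H](O[Si](C)(C)C(C)(C)C)C[C@@]1(O[Si](C)(C)C)C[C@H](O[Si](C)(C)C(C)(C)C)CC=C1O[Si](C)(C)C | intermediate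
21 | (4S,6R)-4-(tert-butyldimethylsilyloxy)-6-[(2S,10Z)-2-(tert-butyldimethylsilyloxy)heptadec-10-enyl]-6-(trimethylsilyloxy)cyclohex-2-en-1-one | CCCCCC/C=C\CCCCCCC[C@H](O[Si](C)(C)C(C)(C)C)C[C@@]1(O[Si](C)(C)C)C[C@H](O[Si](C)(C)C(C)(C)C)C=CC1=O | intermediate
22 | (4S,6R)-4,6-dihydroxy-6-[(2S,10Z)-2-hydroxyheptadec-10-enyl]cyclohex-2-en-1-one | CCCCCC/C=C\CCCCCCC[C@H](O)C[C@@]1(O)C[C@H](O)C=CC1=O | target

## Step count and least certain steps

Total: 14 steps. Longest linear sequence: 11 steps (1 to 22 through 2, 5, 6 and 15; the branch from 7 is equally long).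

**Step 7 (key step).** Silyl migration may begin before 6 is consumed, so that one epoxide adds twice, or the relayed anion 14 may be protonated before the slower second opening, which stops the sequence at the mono-adduct. Fallback, from 6 back to 15: lithiated 1,3-dithiane (n-BuLi, THF) opens 6 to give (2S,10Z)-1-(1,3-dithian-2-yl)heptadec-10-en-2-ol F1. Silylation with TBSCl and imidazole gives its tert-butyldimethylsilyl ether F2. Deprotonation of F2 with t-BuLi in THF/HMPA at −78 °C and alkylation with 10 returns to 15. The two C–C bonds are then made in separate, individually controllable alkylations at the cost of two operations.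

**Step 11.** Facial selectivity at C6 may be poor if the chair preference of the substrate and the catalyst oppose each other. Triethylamine may also trigger E1cB loss of silanol from the β-silyloxy ketone or aldol cyclisation before the benzoin closure; the mirror-image catalyst is the remedy within the step.

**Step 10.** Hydrolysis of the hindered 2,2-dialkyl dithiane may be slow, and long warming of the liberated keto aldehyde invites aldol condensation and β-elimination. Fallback, from 16 back to 18: the order of unmasking is reversed and sulfur is activated by oxidation. PhI(OCOCF3)2 in aqueous MeCN buffered with NaHCO3 at 0 °C converts 16 into the keto acetal (4R,8S,16Z)-4,8-bis(tert-butyldimethylsilyloxy)-1,1-dimethoxytricos-16-en-6-one F3, and brief PPTS treatment in wet acetone then frees the aldehyde to give 18.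

**Step 13 (with step 12).** Palladium hydride formed during the oxidation may isomerise or shift the (Z)-alkene, and adventitious acid may hydrolyse the enol ether back to 19. Fallback, from 19 to 22: the dianion of 19 (LDA, 2.2 equiv, THF, −78 °C) is selenenylated with PhSeCl to give (4S,6R)-4-(tert-butyldimethylsilyloxy)-6-[(2S,10Z)-2-(tert-butyldimethylsilyloxy)heptadec-10-enyl]-6-hydroxy-2-(phenylselanyl)cyclohexan-1-one F4 as a mixture of C2 epimers. Oxidation with H2O2 and pyridine and syn-elimination of the selenoxide give (4S,6R)-4-(tert-butyldimethylsilyloxy)-6-[(2S,10Z)-2-(tert-butyldimethylsilyloxy)heptadec-10-enyl]-6-hydroxycyclohex-2-en-1-one F5. Desilylation under the conditions of step 14 gives 22, with no palladium used.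

**Step 14.** The two secondary tert-butyldimethylsilyl ethers need hours of fluoride treatment, during which acid-promoted dehydration of the γ-hydroxy enone toward aromatic products may compete. Fallback, from 19 to 22: the robust silyl groups are removed at the saturated stage, where dehydration is not a threat, with HF·pyridine to give (2R,4R)-2,4-dihydroxy-2-[(2S,10Z)-2-hydroxyheptadec-10-enyl]cyclohexan-1-one F6. Exhaustive silylation with TMSOTf and Et3N gives (4R,6R)-1,4,6-tris(trimethylsilyloxy)-6-[(2S,10Z)-2-(trimethylsilyloxy)heptadec-10-enyl]cyclohex-1-ene F7. Saegusa–Ito oxidation with Pd(OAc)2 gives (4S,6R)-4,6-bis(trimethylsilyloxy)-6-[(2S,10Z)-2-(trimethylsilyloxy)heptadec-10-enyl]cyclohex-2-en-1-one F8. Its three trimethylsilyl ethers are cleaved by citric acid in methanol at 0 °C within minutes to give 22.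

## Further compounds

F1 | step 7 | (2S,10Z)-1-(1,3-dithian-2-yl)heptadec-10-en-2-ol | CCCCCC/C=C\CCCCCCC[C@H](O)CC1SCCCS1
F2 | step 7 | 2-[(2S,10Z)-2-(tert-butyldimethylsilyloxy)heptadec-10-enyl]-1,3-dithiane | CCCCCC/C=C\CCCCCCC[C@H](O[Si](C)(C)C(C)(C)C)CC1SCCCS1
F3 | step 10 | (4R,8S,16Z)-4,8-bis(tert-butyldimethylsilyloxy)-1,1-dimethoxytricos-16-en-6-one | CCCCCC/C=C\CCCCCCC[C@H](O[Si](C)(C)C(C)(C)C)CC(=O)C[C@H](O[Si](C)(C)C(C)(C)C)CCC(OC)OC
F4 | step 13 | (4S,6R)-4-(tert-butyldimethylsilyloxy)-6-[(2S,10Z)-2-(tert-butyldimethylsilyloxy)heptadec-10-enyl]-6-hydroxy-2-(phenylselanyl)cyclohexan-1-one (C2 epimers) | CCCCCC/C=C\CCCCCCC[C@H](O[Si](C)(C)C(C)(C)C)C[C@@]1(O)C[C@H](O[Si](C)(C)C(C)(C)C)CC([Se]c2ccccc2)C1=O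
F5 | step 13 | (4S,6R)-4-(tert-butyldimethylsilyloxy)-6-[(2S,10Z)-2-(tert-butyldimethylsilyloxy)heptadec-10-enyl]-6-hydroxycyclohex-2-en-1-one | CCCCCC/C=C\CCCCCCC[C@H](O[Si](C)(C)C(C)(C)C)C[C@@]1(O)C[C@H](O[Si](C)(C)C(C)(C)C)C=CC1=O
F6 | step 14 | (2R,4R)-2,4-dihydroxy-2-[(2S,10Z)-2-hydroxyheptadec-10-enyl]cyclohexan-1-one | CCCCCC/C=C\CCCCCCC[C@H](O)C[C@@]1(O)C[C@H](O)CCC1=O
F7 | step 14 | (4R,6R)-1,4,6-tris(trimethylsilyloxy)-6-[(2S,10Z)-2-(trimethylsilyloxy)heptadec-10-enyl]cyclohex-1-ene | CCCCCC/C=C\CCCCCCC[C@H](O[Si](C)(C)C)C[C@@]1(O[Si](C)(C)C)C[C@H](O[Si](C)(C)C)CC=C1O[Si](C)(C)C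
F8 | step 14 | (4S,6R)-4,6-bis(trimethylsilyloxy)-6-[(2S,10Z)-2-(trimethylsilyloxy)heptadec-10-enyl]cyclohex-2-en-1-one | CCCCCC/C=C\CCCCCCC[C@H](O[Si](C)(C)C)C[C@@]1(O[Si](C)(C)C)C[C@H](O[Si](C)(C)C)C=CC1=O
A1 | alternative 1 | (1S,4S)-4-(tert-butyldimethylsilyloxy)-6-methylidenecyclohex-2-en-1-ol | C=C1C[C@H](O[Si](C)(C)C(C)(C)C)C=C[C@@H]1O
A2 | alternative 1 | (Z)-hexadec-9-enenitrile oxide | CCCCCC/C=C\CCCCCCCC#[N+][O-]
A3 | alternative 1 | (5R,6S,9S)-9-(tert-butyldimethylsilyloxy)-3-[(Z)-pentadec-8-enyl]-1-oxa-2-azaspiro[4.5]deca-2,7-dien-6-ol | CCCCCC/C=C\CCCCCCCC1=NO[C@]2(C1)C[C@H](O[Si](C)(C)C(C)(C)C)C=C[C@@H]2O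
A4 | alternative 2 | (−)-quinic acid, (1S,3R,4S,5R)-1,3,4,5-tetrahydroxycyclohexane-1-carboxylic acid | OC(=O)[C@]1(O)C[C@@H](O)[C@@H](O)[C@H](O)C1
A5 | alternative 2 | (3R,5S,13Z)-5-(tert-butyldimethylsilyloxy)-3-[(Z)-3-iodoprop-2-enoyl]-3-(methoxymethoxy)icos-13-enal | CCCCCC/C=C\CCCCCCC[C@H](O[Si](C)(C)C(C)(C)C)C[C@@](OCOC)(CC=O)C(=O)/C=C\I
A6 | alternative 2 | (4S,6S)-4-hydroxy-6-(methoxymethoxy)-6-[(2S,10Z)-2-(tert-butyldimethylsilyloxy)heptadec-10-enyl]cyclohex-2-en-1-one (C6 arranged as in 22; the descriptor changes with the silyl ether) | CCCCCC/C=C\CCCCCCC[C@H](O[Si](C)(C)C(C)(C)C)C[C@@]1(OCOC)C[C@H](O)C=CC1=O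
A7 | alternative 3 | (4S,6S,14Z)-6-(tert-butyldimethylsilyloxy)-4-hydroxy-4-[2-(phenylsulfinyl)acetyl]henicos-14-enal | CCCCCC/C=C\CCCCCCC[C@H](O[Si](C)(C)C(C)(C)C)C[C@@](O)(CCC=O)C(=O)CS(=O)c1ccccc1
A8 | alternative 3 | (4S,6S)-4,6-dihydroxy-6-[(2S,10Z)-2-(tert-butyldimethylsilyloxy)heptadec-10-enyl]cyclohex-2-en-1-one (C6 arranged as in 22; the descriptor changes with the silyl ether) | CCCCCC/C=C\CCCCCCC[C@H](O[Si](C)(C)C(C)(C)C)C[C@@]1(O)C[C@H](O)C=CC1=O
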